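Ring A (C1 carbinol, C2=C3 tetrasubstituted alkene, C4 gem-dimethyl, C5 and C6 methylenes) is disconnected at C6–C1. The key step closes it by an intramolecular B-alkyl Suzuki–Miyaura coupling: the vinyl group on the quaternary C4 (C5=C6, from a reverse-prenyl ketone) is hydroborated and the C6 borane couples with a (Z)-iodoalkene at C1 whose geometry is set by a neighbouring tertiary carbinol at C3. That carbinol is a temporary oxidation level: oxidative 1,3-transposition and enantioselective reduction turn it into the C1 alcohol and the C2=C3 alkene. The chain is then extended by anti-carbomagnesiation of propargyl alcohol, a glycidate sets the lactone stereocentre, and an intramolecular Wittig reaction closes the butenolide.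

Key step: step 7

Remark: TBS = tert-butyldimethylsilyl; tributyl[(1-ethoxyethoxy)methyl]stannane is assumed to be made in one operation from commercial (tributylstannyl)methanol and ethyl vinyl ether, so compounds 29 to 31 arise as inconsequential mixtures of epimers at the acetal carbon.

Step 1
Reactants: 1 prenylmagnesium chloride; 2 acetic anhydride
Product: 3 3,3-dimethylpent-4-en-2-one
Conditions: THF, −78 °C, inverse addition to Ac2O (3 equiv); aq. NH4Cl
Reagents that add atoms: none
Why: Allylic Grignard reagents are acylated with allylic transposition (SE2′) at the more substituted terminus, so addition to excess anhydride at low temperature should give the α,α-dimethyl β,γ-unsaturated ketone (reverse prenylation) without a second addition.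

Step 2
Reactants: 4 5-chloro-2-methylpent-2-ene
Product: 5 (2E)-5-chloro-2-methylpent-2-en-1-ol
Conditions: SeO2 (0.1 equiv), t-BuOOH (2 equiv), CH2Cl2, 0 °C → rt
Reagents that add atoms: tert-butyl hydroperoxide, CC(C)(C)OO (terminal oxidant; the oxygen is passed on through selenium dioxide, O=[Se]=O)
Why: Riley allylic oxidation (ene reaction, then [2,3]-sigmatropic shift) is selective for the methyl group trans to the chain of a trisubstituted alkene, which fixes the E geometry of the allylic alcohol.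

Step 3
Reactants: 5 (2E)-5-chloro-2-methylpent-2-en-1-ol
Product: 6 (2E)-1-bromo-5-chloro-2-methylpent-2-ene
Conditions: PBr3 (0.4 equiv), Et2O, −10 °C
Reagents that add atoms: phosphorus tribromide, BrP(Br)Br
Why: SN2 bromination of the primary allylic alcohol through its phosphite ester keeps the alkene geometry and leaves the less reactive primary alkyl chloride untouched.

Step 4
Reactants: 3 3,3-dimethylpent-4-en-2-one; 6 (2E)-1-bromo-5-chloro-2-methylpent-2-ene
Product: 8 (7E)-10-chloro-3,3,7-trimethyldeca-1,7-dien-4-one, via lithium enolate 7 (not isolated)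
Conditions: LiN(i-Pr)2, THF, −78 °C; then 6, −78 → 0 °C
Reagents that add atoms: none
Why: Ketone 3 can enolise only at its methyl group and the allylic bromide is far more electrophilic than the alkyl chloride, so the enolate alkylation should be regio- and chemoselective.

Step 5
Reactants: 8 (7E)-10-chloro-3,3,7-trimethyldeca-1,7-dien-4-one; 9 ethynylmagnesium bromide
Product: 10 (6E)-9-chloro-6-methyl-3-(2-methylbut-3-en-2-yl)non-6-en-1-yn-3-ol (racemic)
Conditions: THF, 0 °C → rt; aq. NH4Cl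
Reagents that add atoms: none
Why: 1,2-Addition of the alkynyl Grignard reagent gives the tertiary propargylic alcohol as a racemate, which is acceptable because this carbinol centre (future ring C3) is erased by the later transposition.

Step 6
Reactants: 10 (6E)-9-chloro-6-methyl-3-(2-methylbut-3-en-2-yl)non-6-en-1-yn-3-ol
Product: 12 (1Z,6E)-9-chloro-1-iodo-2,6-dimethyl-3-(2-methylbut-3-en-2-yl)nona-1,6-dien-3-ol (racemic), via alkenylmagnesium alkoxide 11 (not isolated)
Conditions: MeMgBr (4 equiv), CuI (0.2 equiv), Et2O–THF, −10 °C → rt; then I2, −78 → 0 °C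
Reagents that add atoms: methylmagnesium bromide, C[Mg]Br; iodine, II
Why: Copper-catalysed, alkoxide-directed anti-carbomagnesiation delivers the methyl group to the alkyne carbon next to the magnesium alkoxide and magnesium to the terminal carbon within a five-membered chelate, so that iodinolysis with retention places iodine cis to the carbinol carbon (Z-iodoalkene).

Step 7
Reactants: 12 (1Z,6E)-9-chloro-1-iodo-2,6-dimethyl-3-(2-methylbut-3-en-2-yl)nona-1,6-dien-3-ol
Product: 14 1-[(3E)-6-chloro-3-methylhex-3-en-1-yl]-2,6,6-trimethylcyclohex-2-en-1-ol (racemic), via B-alkyl borane 13 (not isolated)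
Conditions: 9-BBN (2.2 equiv), THF, 0 °C → rt; then Pd(dppf)Cl2 (10 mol %), AsPh3, Cs2CO3, DMF–THF–H2O, 50 °C, high dilution
Reagents that add atoms: none
Why: Anti-Markovnikov hydroboration with 9-BBN puts boron on the terminal carbon of the vinyl group (ring C6); oxidative addition of zerovalent palladium into the C1–I bond, base-assisted transmetalation of the B-alkyl group and reductive elimination then forge the C6–C1 bond. The closest known reaction type is the intramolecular B-alkyl Suzuki–Miyaura coupling that converts haloalkenyl boranes into five- and six-membered cycloalkenes. The six-membered carbocycle closes by C(sp3)–C(sp2) reductive elimination from a seven-membered palladacycle, in an endo sense with respect to the iodoalkene, so that the C1=C2 double bond ends inside the ring. No new stereocentre is created; the racemic tertiary carbinol at C3 is a relay that step 8 erases. The step needs chemoselective hydroboration of the monosubstituted alkene over the trisubstituted chain alkene and the hindered iodoalkene (secured by the steric demand of 9-BBN) and intramolecular over intermolecular coupling (secured by the Z geometry that holds iodine next to the tether, by the gem-dimethyl group at C4 and by dilution).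

Step 8
Reactants: 14 1-[(3E)-6-chloro-3-methylhex-3-en-1-yl]-2,6,6-trimethylcyclohex-2-en-1-ol
Product: 15 3-[(3E)-6-chloro-3-methylhex-3-en-1-yl]-2,4,4-trimethylcyclohex-2-en-1-one
Conditions: pyridinium chlorochromate [C5H5NH][CrO3Cl] (3 equiv), 4 Å molecular sieves, CH2Cl2, rt
Reagents that add atoms: pyridinium chlorochromate, [O-][Cr](=O)(=O)Cl.c1cc[nH+]cc1 (supplies the carbonyl oxygen)
Why: Babler–Dauben oxidation: the 1,3-oxidative transposition of the tertiary allylic alcohol through a [3,3]-sigmatropic shift at chromium moves oxygen to C1 and the double bond into the C2=C3 position, giving the tetrasubstituted enone.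

Step 9
Reactants: 15 3-[(3E)-6-chloro-3-methylhex-3-en-1-yl]-2,4,4-trimethylcyclohex-2-en-1-one
Product: 16 (1S)-3-[(3E)-6-chloro-3-methylhex-3-en-1-yl]-2,4,4-trimethylcyclohex-2-en-1-ol
Conditions: (R)-2-methyl-CBS-oxazaborolidine (0.2 equiv), catecholborane, toluene, −78 °C
Reagents that add atoms: none
Why: Corey–Bakshi–Shibata reduction: the ketone binds the oxazaborolidine with its alkenyl (C2) side as the large group and the C6 methylene as the small group, so the (R)-catalyst should deliver hydride to the face that gives the (S)-allylic alcohol.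

Step 10
Reactants: 16 (1S)-3-[(3E)-6-chloro-3-methylhex-3-en-1-yl]-2,4,4-trimethylcyclohex-2-en-1-ol
Product: 17 tert-butyl{[(1S)-3-[(3E)-6-chloro-3-methylhex-3-en-1-yl]-2,4,4-trimethylcyclohex-2-en-1-yl]oxy}dimethylsilane
Conditions: TBSCl, imidazole, DMF, rt
Reagents that add atoms: tert-butyldimethylsilyl chloride, CC(C)(C)[Si](C)(C)Cl
Why: Standard silylation of the secondary allylic alcohol protects it against the organomagnesium and organolithium steps that follow.

Step 11
Reactants: 17 the silyl ether of step 10; 18 prop-2-yn-1-ol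
Product: 22 (2Z,5E)-2-(iodomethylidene)-6-methyl-8-[(3S)-3-(TBS-oxy)-2,6,6-trimethylcyclohex-1-en-1-yl]oct-5-en-1-ol, via chloromagnesium propargyl alkoxide 19 (not isolated), via Grignard reagent 20 (not isolated), via alkenylmagnesium alkoxide 21 (not isolated)
Conditions: 18 (1.3 equiv), i-PrMgCl (1.3 equiv), THF, −20 °C; separately 17, Mg, THF, reflux; combine, CuI (0.2 equiv), Et2O–THF, −10 °C → rt; then I2, −78 → 0 °C
Reagents that add atoms: iodine, II
Why: The primary chloride forms a Grignard reagent that adds to the magnesium alkoxide of propargyl alcohol by copper-catalysed anti-carbomagnesiation (alkyl to the internal carbon, magnesium to the terminal carbon in a five-membered chelate), and iodinolysis then gives the (Z)-3-iodo-2-alkylallyl alcohol with iodine cis to the hydroxymethyl group.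

Step 12
Reactants: 22 the iodo allylic alcohol of step 11
Product: 23 tert-butyl{[(2Z,5E)-2-(iodomethylidene)-6-methyl-8-[(3S)-3-(TBS-oxy)-2,6,6-trimethylcyclohex-1-en-1-yl]oct-5-en-1-yl]oxy}dimethylsilane
Conditions: TBSCl, imidazole, DMF, rt
Reagents that add atoms: tert-butyldimethylsilyl chloride, CC(C)(C)[Si](C)(C)Cl
Why: Silylation of the primary allylic alcohol allows the iodine–lithium exchange and keeps this hydroxyl out of the later lactone-forming step.

Step 13
Reactants: 23 the bis-silylated alkenyl iodide; 24 methyl (2S)-oxirane-2-carboxylate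
Product: 27 methyl (2S,4Z,8E)-2-hydroxy-9-methyl-5-[(TBS-oxy)methyl]-11-[(3S)-3-(TBS-oxy)-2,6,6-trimethylcyclohex-1-en-1-yl]undeca-4,8-dienoate, via alkenyllithium 25 (not isolated), via alkenylmagnesium bromide 26 (not isolated)
Conditions: t-BuLi (2.1 equiv), Et2O, −78 °C; MgBr2·OEt2; then CuI (0.1 equiv), 24, THF, −40 °C; aq. NH4Cl
Reagents that add atoms: none
Why: Iodine–lithium exchange and transmetalation proceed with retention of the alkene geometry, and the copper-catalysed SN2 opening of the glycidate at its unsubstituted carbon leaves the C–O stereocentre untouched, so the (S)-epoxide gives the (S)-α-hydroxy ester.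

Step 14
Reactants: 27 the α-hydroxy ester
Product: 28 (2S,4Z,8E)-2-hydroxy-N-methoxy-N,9-dimethyl-5-[(TBS-oxy)methyl]-11-[(3S)-3-(TBS-oxy)-2,6,6-trimethylcyclohex-1-en-1-yl]undeca-4,8-dienamide
Conditions: MeNH(OMe)·HCl, i-PrMgCl, THF, −20 → 0 °C
Reagents that add atoms: N,O-dimethylhydroxylamine hydrochloride, CNOC.Cl
Why: Aminolysis of the methyl ester by the magnesium amide of N,O-dimethylhydroxylamine (Weinreb amide formation) tolerates the free hydroxyl group as its magnesium alkoxide and does not touch the stereocentre.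

Step 15
Reactants: 28 the Weinreb amide
Product: 29 (3S,5Z,9E)-1-(1-ethoxyethoxy)-3-hydroxy-10-methyl-6-[(TBS-oxy)methyl]-12-[(3S)-3-(TBS-oxy)-2,6,6-trimethylcyclohex-1-en-1-yl]dodeca-5,9-dien-2-one
Conditions: Bu3SnCH2OCH(CH3)OEt, n-BuLi, THF, −78 °C; then 28, −78 °C; aq. NH4Cl
Reagents that add atoms: tributyl[(1-ethoxyethoxy)methyl]stannane, CCCC[Sn](CCCC)(CCCC)COC(C)OCC
Why: The α-alkoxymethyllithium reagent made by tin–lithium exchange adds only once to the Weinreb amide because the chelated tetrahedral adduct survives until work-up, which gives the protected α,α′-dihydroxy ketone.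

Step 16
Reactants: 29 the α-hydroxy ketone
Product: 31 (5S)-4-[(1-ethoxyethoxy)methyl]-5-[(2Z,6E)-7-methyl-3-[(TBS-oxy)methyl]-9-[(3S)-3-(TBS-oxy)-2,6,6-trimethylcyclohex-1-en-1-yl]nona-2,6-dien-1-yl]furan-2(5H)-one, via acyl ylide 30 (not isolated)
Conditions: Ph3P=C=C=O, toluene, 80 °C
Reagents that add atoms: (triphenylphosphoranylidene)ketene, O=C=C=P(c1ccccc1)(c1ccccc1)c1ccccc1
Why: The hydroxyl group adds to the ketene ylide to give a stabilised acyl ylide that undergoes intramolecular Wittig olefination with the adjacent ketone, closing the butenolide under neutral conditions that should not epimerise the oxygen-bearing stereocentre.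

Step 17
Reactants: 31 the protected butenolide
Product: 32 (5S)-4-(hydroxymethyl)-5-[(2Z,6E)-3-(hydroxymethyl)-9-[(3S)-3-hydroxy-2,6,6-trimethylcyclohex-1-en-1-yl]-7-methylnona-2,6-dien-1-yl]furan-2(5H)-one
Conditions: aq. HF, MeCN, 0 °C
Reagents that add atoms: none
Why: Aqueous hydrogen fluoride cleaves both silyl ethers and hydrolyses the acetal in one operation under conditions mild enough for the butenolide and the allylic alcohols.

Compound list
1 | prenylmagnesium chloride (3-methylbut-2-en-1-ylmagnesium chloride, solution in THF) | CC(C)=CC[Mg]Cl | starting material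
2 | acetic anhydride | CC(=O)OC(C)=O | starting material
3 | 3,3-dimethylpent-4-en-2-one | CC(=O)C(C)(C)C=C | intermediate
4 | 5-chloro-2-methylpent-2-ene | CC(C)=CCCCl | starting material
5 | (2E)-5-chloro-2-methylpent-2-en-1-ol | OC/C(C)=C/CCCl | intermediate
6 | (2E)-1-bromo-5-chloro-2-methylpent-2-ene | BrC/C(C)=C/CCCl | intermediate
7 | lithium 3,3-dimethylpenta-1,4-dien-2-olate (enolate of 3) | C=CC(C)(C)C(=C)O[Li] | intermediate (not isolated)
8 | (7E)-10-chloro-3,3,7-trimethyldeca-1,7-dien-4-one | C=CC(C)(C)C(=O)CC/C(C)=C/CCCl | intermediate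
9 | ethynylmagnesium bromide | C#C[Mg]Br | starting material
10 | (6E)-9-chloro-6-methyl-3-(2-methylbut-3-en-2-yl)non-6-en-1-yn-3-ol, racemic | C=CC(C)(C)C(O)(C#C)CC/C(C)=C/CCCl | intermediate
11 | bromomagnesium alkoxide of the (1Z)-alkenylmagnesium bromide from 10 (magnesium on the terminal alkene carbon, cis to the oxygen-bearing carbon) | Br[Mg]/C=C(/C)C(O[Mg]Br)(CC/C(C)=C/CCCl)C(C)(C)C=C | intermediate (not isolated)
12 | (1Z,6E)-9-chloro-1-iodo-2,6-dimethyl-3-(2-methylbut-3-en-2-yl)nona-1,6-dien-3-ol, racemic | I/C=C(/C)C(O)(CC/C(C)=C/CCCl)C(C)(C)C=C | intermediate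
13 | 9-[(7E)-10-chloro-4-hydroxy-4-[(1Z)-1-iodoprop-1-en-2-yl]-3,3,7-trimethyldec-7-en-1-yl]-9-borabicyclo[3.3.1]nonane | I/C=C(/C)C(O)(CC/C(C)=C/CCCl)C(C)(C)CCB1C2CCCC1CCC2 | intermediate (not isolated)
14 | 1-[(3E)-6-chloro-3-methylhex-3-en-1-yl]-2,6,6-trimethylcyclohex-2-en-1-ol, racemic | CC1=CCCC(C)(C)C1(O)CC/C(C)=C/CCCl | intermediate
15 | 3-[(3E)-6-chloro-3-methylhex-3-en-1-yl]-2,4,4-trimethylcyclohex-2-en-1-one | CC1=C(CC/C(C)=C/CCCl)C(C)(C)CCC1=O | intermediate
16 | (1S)-3-[(3E)-6-chloro-3-methylhex-3-en-1-yl]-2,4,4-trimethylcyclohex-2-en-1-ol | CC1=C(CC/C(C)=C/CCCl)C(C)(C)CC[C@@H]1O | intermediate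
17 | tert-butyl{[(1S)-3-[(3E)-6-chloro-3-methylhex-3-en-1-yl]-2,4,4-trimethylcyclohex-2-en-1-yl]oxy}dimethylsilane | CC1=C(CC/C(C)=C/CCCl)C(C)(C)CC[C@@H]1O[Si](C)(C)C(C)(C)C | intermediate
18 | prop-2-yn-1-ol (propargyl alcohol) | C#CCO | starting material
19 | chloromagnesium prop-2-yn-1-olate | C#CCO[Mg]Cl | intermediate (not isolated)
20 | {(3E)-4-methyl-6-[(3S)-3-(TBS-oxy)-2,6,6-trimethylcyclohex-1-en-1-yl]hex-3-en-1-yl}magnesium chloride | CC1=C(CC/C(C)=C/CC[Mg]Cl)C(C)(C)CC[C@@H]1O[Si](C)(C)C(C)(C)C | intermediate (not isolated)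
21 | chloromagnesium alkoxide of the (1Z,5E)-alkenylmagnesium chloride formed from 19 and 20 (magnesium on the terminal alkene carbon, cis to the CH2O group) | CC1=C(CC/C(C)=C/CC/C(CO[Mg]Cl)=C/[Mg]Cl)C(C)(C)CC[C@@H]1O[Si](C)(C)C(C)(C)C | intermediate (not isolated)
22 | (2Z,5E)-2-(iodomethylidene)-6-methyl-8-[(3S)-3-(TBS-oxy)-2,6,6-trimethylcyclohex-1-en-1-yl]oct-5-en-1-ol | CC1=C(CC/C(C)=C/CC/C(CO)=C/I)C(C)(C)CC[C@@H]1O[Si](C)(C)C(C)(C)C | intermediate
23 | tert-butyl{[(2Z,5E)-2-(iodomethylidene)-6-methyl-8-[(3S)-3-(TBS-oxy)-2,6,6-trimethylcyclohex-1-en-1-yl]oct-5-en-1-yl]oxy}dimethylsilane | CC1=C(CC/C(C)=C/CC/C(CO[Si](C)(C)C(C)(C)C)=C/I)C(C)(C)CC[C@@H]1O[Si](C)(C)C(C)(C)C | intermediate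
24 | methyl (2S)-oxirane-2-carboxylate (methyl (S)-glycidate) | COC(=O)[C@@H]1CO1 | starting material
25 | (1Z,5E)-alkenyllithium from 23 (lithium in place of iodine) | CC1=C(CC/C(C)=C/CC/C(CO[Si](C)(C)C(C)(C)C)=C/[Li])C(C)(C)CC[C@@H]1O[Si](C)(C)C(C)(C)C | intermediate (not isolated)
26 | (1Z,5E)-alkenylmagnesium bromide from 25 | CC1=C(CC/C(C)=C/CC/C(CO[Si](C)(C)C(C)(C)C)=C/[Mg]Br)C(C)(C)CC[C@@H]1O[Si](C)(C)C(C)(C)C | intermediate (not isolated)
27 | methyl (2S,4Z,8E)-2-hydroxy-9-methyl-5-[(TBS-oxy)methyl]-11-[(3S)-3-(TBS-oxy)-2,6,6-trimethylcyclohex-1-en-1-yl]undeca-4,8-dienoate | CC1=C(CC/C(C)=C/CC/C(CO[Si](C)(C)C(C)(C)C)=C/C[C@H](O)C(=O)OC)C(C)(C)CC[C@@H]1O[Si](C)(C)C(C)(C)C | intermediate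
28 | (2S,4Z,8E)-2-hydroxy-N-methoxy-N,9-dimethyl-5-[(TBS-oxy)methyl]-11-[(3S)-3-(TBS-oxy)-2,6,6-trimethylcyclohex-1-en-1-yl]undeca-4,8-dienamide | CC1=C(CC/C(C)=C/CC/C(CO[Si](C)(C)C(C)(C)C)=C/C[C@H](O)C(=O)N(C)OC)C(C)(C)CC[C@@H]1O[Si](C)(C)C(C)(C)C | intermediate
29 | (3S,5Z,9E)-1-(1-ethoxyethoxy)-3-hydroxy-10-methyl-6-[(TBS-oxy)methyl]-12-[(3S)-3-(TBS-oxy)-2,6,6-trimethylcyclohex-1-en-1-yl]dodeca-5,9-dien-2-one (acetal carbon unassigned) | CC1=C(CC/C(C)=C/CC/C(CO[Si](C)(C)C(C)(C)C)=C/C[C@H](O)C(=O)COC(C)OCC)C(C)(C)CC[C@@H]1O[Si](C)(C)C(C)(C)C | intermediate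
30 | (triphenylphosphoranylidene)acetate ester of the hydroxyl group of 29 (acyl ylide) | CC1=C(CC/C(C)=C/CC/C(CO[Si](C)(C)C(C)(C)C)=C/C[C@H](OC(=O)C=P(c2ccccc2)(c2ccccc2)c2ccccc2)C(=O)COC(C)OCC)C(C)(C)CC[C@@H]1O[Si](C)(C)C(C)(C)C | intermediate (not isolated)
31 | (5S)-4-[(1-ethoxyethoxy)methyl]-5-[(2Z,6E)-7-methyl-3-[(TBS-oxy)methyl]-9-[(3S)-3-(TBS-oxy)-2,6,6-trimethylcyclohex-1-en-1-yl]nona-2,6-dien-1-yl]furan-2(5H)-one (acetal carbon unassigned) | CC1=C(CC/C(C)=C/CC/C(CO[Si](C)(C)C(C)(C)C)=C/C[C@@H]2OC(=O)C=C2COC(C)OCC)C(C)(C)CC[C@@H]1O[Si](C)(C)C(C)(C)C | intermediate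
32 | (5S)-4-(hydroxymethyl)-5-[(2Z,6E)-3-(hydroxymethyl)-9-[(3S)-3-hydroxy-2,6,6-trimethylcyclohex-1-en-1-yl]-7-methylnona-2,6-dien-1-yl]furan-2(5H)-one | CC1=C(CC/C(C)=C/CC/C(=C/C[C@@H]2OC(=O)C=C2CO)CO)C(C)(C)CC[C@@H]1O | target

Total step count: 17. Longest linear sequence: 16 (steps 2 to 17, from 5-chloro-2-methylpent-2-ene).

Steps most likely to fail

Step 7 (key step). Transmetalation of the neopentyl-type B-alkyl group to the hindered, alkoxide-flanked alkenylpalladium centre may be slow, so that protodeboronation or reduction of the iodoalkene outruns ring closure. The fallback sets out from 12 and returns at 14. The same 9-BBN hydroboration is followed by oxidative work-up (NaBO3, H2O) to give the primary alcohol (7E)-10-chloro-4-[(1Z)-1-iodoprop-1-en-2-yl]-3,3,7-trimethyldec-7-ene-1,4-diol F1. Appel iodination (I2, PPh3, imidazole; the tertiary alcohol is inert) gives the primary iodide (7E)-10-chloro-1-iodo-4-[(1Z)-1-iodoprop-1-en-2-yl]-3,3,7-trimethyldec-7-en-4-ol F2. Zinc dust inserts selectively into the C(sp3)–I bond (DMF, rt), and an intramolecular Negishi coupling with Pd(PPh3)4 closes the same C6–C1 bond to give 14.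

Step 6. Carbomagnesiation at the very hindered tertiary propargylic alkoxide may be sluggish or regio-unselective, and copper-mediated methylation of the alkyl chloride may compete during the long reaction time. The fallback sets out from 10 and returns at 15; it introduces the C2 methyl group only after ring closure.
- Hydroxyl-directed trans-hydroalumination with NaAlH2(OCH2CH2OMe)2 and iodinolysis gives the iodoalkene (1Z,6E)-9-chloro-1-iodo-6-methyl-3-(2-methylbut-3-en-2-yl)nona-1,6-dien-3-ol F3.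
- The 9-BBN and palladium closure of step 7 gives 1-[(3E)-6-chloro-3-methylhex-3-en-1-yl]-6,6-dimethylcyclohex-2-en-1-ol F4.
- Oxidative transposition as in step 8 gives 3-[(3E)-6-chloro-3-methylhex-3-en-1-yl]-4,4-dimethylcyclohex-2-en-1-one F5.
- α-Iodination (I2, pyridine, CH2Cl2) gives 3-[(3E)-6-chloro-3-methylhex-3-en-1-yl]-2-iodo-4,4-dimethylcyclohex-2-en-1-one F6.
- Stille methylation (Me4Sn, Pd(PPh3)4, CuI, NMP) gives 15.

Step 13. The alkenyl metal may attack the ester carbonyl of the glycidate, or the hindered trisubstituted alkenylcopper may react too slowly with the epoxide. The fallback sets out from 23 and returns at 32; the lactone stereocentre is then set by a catalyst and not by the chiral pool.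
- Alkenyllithium 25 is trapped with ethylene oxide (BF3·OEt2, −78 °C) to give the homoallylic alcohol (3Z,7E)-8-methyl-4-[(TBS-oxy)methyl]-10-[(3S)-3-(TBS-oxy)-2,6,6-trimethylcyclohex-1-en-1-yl]deca-3,7-dien-1-ol F7.
- Dess–Martin periodinane (NaHCO3, CH2Cl2, 0 °C) gives the aldehyde (3Z,7E)-8-methyl-4-[(TBS-oxy)methyl]-10-[(3S)-3-(TBS-oxy)-2,6,6-trimethylcyclohex-1-en-1-yl]deca-3,7-dienal F8, which is used at once.
- A catalytic asymmetric Nozaki–Hiyama–Kishi coupling (CrCl2, NiCl2, chiral sulfonamide ligand, Mn, TMSCl) with methyl (2Z)-3-iodo-4-(TBS-oxy)but-2-enoate, COC(=O)/C=C(\I)CO[Si](C)(C)C(C)(C)C, is followed by lactonisation in the flask. This gives the tris-silylated butenolide (5S)-4-[(TBS-oxy)methyl]-5-[(2Z,6E)-7-methyl-3-[(TBS-oxy)methyl]-9-[(3S)-3-(TBS-oxy)-2,6,6-trimethylcyclohex-1-en-1-yl]nona-2,6-dien-1-yl]furan-2(5H)-one F9.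
- Aqueous HF in MeCN as in step 17 gives 32.

Further compounds
F1 | step 7 | (7E)-10-chloro-4-[(1Z)-1-iodoprop-1-en-2-yl]-3,3,7-trimethyldec-7-ene-1,4-diol | I/C=C(/C)C(O)(CC/C(C)=C/CCCl)C(C)(C)CCO
F2 | step 7 | (7E)-10-chloro-1-iodo-4-[(1Z)-1-iodoprop-1-en-2-yl]-3,3,7-trimethyldec-7-en-4-ol | I/C=C(/C)C(O)(CC/C(C)=C/CCCl)C(C)(C)CCI
F3 | step 6 | (1Z,6E)-9-chloro-1-iodo-6-methyl-3-(2-methylbut-3-en-2-yl)nona-1,6-dien-3-ol | I/C=C\C(O)(CC/C(C)=C/CCCl)C(C)(C)C=C
F4 | step 6 | 1-[(3E)-6-chloro-3-methylhex-3-en-1-yl]-6,6-dimethylcyclohex-2-en-1-ol | OC1(CC/C(C)=C/CCCl)C=CCCC1(C)C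
F5 | step 6 | 3-[(3E)-6-chloro-3-methylhex-3-en-1-yl]-4,4-dimethylcyclohex-2-en-1-one | O=C1C=C(CC/C(C)=C/CCCl)C(C)(C)CC1
F6 | step 6 | 3-[(3E)-6-chloro-3-methylhex-3-en-1-yl]-2-iodo-4,4-dimethylcyclohex-2-en-1-one | O=C1C(I)=C(CC/C(C)=C/CCCl)C(C)(C)CC1
F7 | step 13 | (3Z,7E)-8-methyl-4-[(TBS-oxy)methyl]-10-[(3S)-3-(TBS-oxy)-2,6,6-trimethylcyclohex-1-en-1-yl]deca-3,7-dien-1-ol | CC1=C(CC/C(C)=C/CC/C(CO[Si](C)(C)C(C)(C)C)=C/CCO)C(C)(C)CC[C@@H]1O[Si](C)(C)C(C)(C)C
F8 | step 13 | (3Z,7E)-8-methyl-4-[(TBS-oxy)methyl]-10-[(3S)-3-(TBS-oxy)-2,6,6-trimethylcyclohex-1-en-1-yl]deca-3,7-dienal | CC1=C(CC/C(C)=C/CC/C(CO[Si](C)(C)C(C)(C)C)=C/CC=O)C(C)(C)CC[C@@H]1O[Si](C)(C)C(C)(C)C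
F9 | step 13 | (5S)-4-[(TBS-oxy)methyl]-5-[(2Z,6E)-7-methyl-3-[(TBS-oxy)methyl]-9-[(3S)-3-(TBS-oxy)-2,6,6-trimethylcyclohex-1-en-1-yl]nona-2,6-dien-1-yl]furan-2(5H)-one | CC1=C(CC/C(C)=C/CC/C(CO[Si](C)(C)C(C)(C)C)=C/C[C@@H]2OC(=O)C=C2CO[Si](C)(C)C(C)(C)C)C(C)(C)CC[C@@H]1O[Si](C)(C)C(C)(C)C
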